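## Structural features

Perlatolic acid (14) is a para-depside of two unfused benzene rings: ring A is a 2-hydroxy-4-methoxy-6-pentylbenzoyl unit, ring B is 2,4-dihydroxy-6-pentylbenzoic acid, and the only link is the aryl ester from the ring A carbonyl carbon to the oxygen on C4 of ring B. There is no stereocenter, so the whole problem is one of regiochemistry and chemoselectivity. Each ring is a 1,2,4,6-tetrasubstituted benzene in which a pentyl chain (C6), a carboxyl carbon (C1) and an oxygen (C2) sit on three neighbouring carbons, with a second oxygen at C4. The fragile groups are the depside ester, an activated aryl ester that hydroxide, alkoxides and amines cleave, and the two ortho-hydroxybenzoic acid units, which lose CO2 on heating or in strong acid; the acid and phenols of ring B must therefore be released last and under neutral conditions. The real difficulty lies in ring A: the contiguous pentyl/carboxyl/oxygen pattern must be made with the C2 and C4 oxygens told apart (free OH at C2, methyl ether at C4), and its carboxyl must then be joined to the C4 oxygen of ring B and to no other nucleophilic site. Ring B is the unmodified acid 10 and can be bought complete. The key step uses the fact that C6 and C1 of ring A are neighbours and that C1 is flanked on its other side by the oxygen-bearing C2: an aryne spanning C1 and C6 with an alkoxy group on C2 accepts a carbon nucleophile at C6 and leaves a carbanion at C1 for a carbon electrophile. The C2 oxygen, lying next to the carbonyl, can afterwards be freed from its methyl ether by chelation, which the C4 methoxy group cannot share.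

## Logic of the disconnections

14 ⇒ 13. The bond concerned is the carboxyl O–CH2 bond of a benzyl ester on ring B. The ring B carboxyl must be masked while the depside ester is formed, otherwise it would be activated itself. Benzyl is chosen because it leaves by neutral hydrogenolysis, whereas hydroxide would cleave the depside ester and hot acid would decarboxylate. The forward step must spare the aryl ester, the aryl methyl ether and the phenols.

13 ⇒ 9 + 11 (through 12). The acyl C–O bond between the ring A carbonyl carbon and the C4 oxygen of ring B is cut. It is the only bond between the rings, it is a carbon–heteroatom bond, and cutting it splits the molecule into two halves of similar size that share one carbon skeleton. The forward step must activate 9 although its own ortho hydroxyl is free, and must acylate the 4-OH of 11 in preference to the chelated 2-OH.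

11 ⇒ 10. The benzyl–oxygen bond of the ester is cut. 10 already carries the complete substitution pattern of ring B, so this half of the target costs one protecting step. The forward step must alkylate the carboxylate and not a phenol, and must stay cool enough to avoid decarboxylation.

9 ⇒ 8. The O–CH3 bond at C2 of ring A is re-formed in the retrosynthetic sense. The gain is that 8 and its precursor carry two identical ether groups, so the oxygen differentiation is postponed to a stage where the neighbouring carboxyl can direct it. The forward step must stop at the chelated ether and leave the 4-OMe intact.

8 ⇒ 3 + 2 + 4 (through 5, 6 and 7). The ring A bonds C6–pentyl and C1–carboxyl are cut together. They are neighbours, and the aryne between these two carbons is polarised by the oxygen on C2, so nucleophile and electrophile are placed without a directing group being added or removed. A tetrasubstituted benzoic acid is thereby reduced to a symmetrical trisubstituted fluoroarene, an alkyllithium and a one-carbon electrophile, with two skeletal bonds formed in one flask. The demands are: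
- deprotonation next to fluorine, not between the two methoxy groups;
- addition of 2 to the aryne carbon remote from the adjacent methoxy group;
- an excess of 2 throughout, so that 7 does not compete for 6.

The symmetrical dioxygenation of 3 is kept on purpose. An analogue with two different ether groups would have two non-equivalent fluorine-flanked positions and would give two arynes.

2 ⇒ 1. The C–Li bond is traced back to the C–Cl bond of the cheap primary chloride. The chloride is preferred to the bromide because Wurtz coupling is slower and the LiCl formed is insoluble in hydrocarbon. The forward step needs rigorous exclusion of air and water, and titration of the solution.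

## Other disconnections considered

Alternative 1: Ring B is opened at its C1–C6 bond to the linear benzyl 3,5,7-trioxododecanoate (A1). In the forward direction A1 would be folded with Cs2CO3 so that C2 adds to the C7 ketone; dehydration and enolisation would then give benzyl 2,4-dihydroxy-6-pentylbenzoate (A2), which is the same compound as 11.
- In favour: the closure copies the polyketide biosynthesis, runs under mild base and delivers the benzyl ester directly. The carboxylate-versus-phenol selectivity of step 4 never arises, which is a point on which it is better than the chosen plan. It would also make the route independent of purchased 10.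
- Against: A1 is an unstable poly-β-carbonyl compound that must be assembled in several steps. It can also close in other ways, by Claisen attack of C6 on the ester to an acylphloroglucinol or by enol lactonisation to a 4-hydroxypyranone.
- Comparison: structurally it addresses ring B, which the chosen plan buys, and not the ring A problem of differentiated oxygens; it could only replace step 4. Mechanistically it is a ring-forming aldol condensation whose regiochemistry rests on chain folding, whereas the chosen key step functionalises an existing ring and lets the aryne polarisation set the regiochemistry. In step economy it is longer, since A2 is otherwise one step from 10. On stereochemistry the two are equal, as neither has any to control.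

Alternative 2: Ring A is cut at C3–C4 and C1–C6 into a three-carbon dinucleophile, 1-methoxy-1,3-bis(trimethylsilyloxy)buta-1,3-diene (A3), and a three-carbon dielectrophile, 1,1-dimethoxyoct-1-en-3-one (A4). Under TiCl4 the terminal carbon of A3 would add to the acetal carbon of A4 and the central carbon to the ketone; aromatisation would give methyl 2-hydroxy-4-methoxy-6-pentylbenzoate (A5).
- In favour: the ring would arrive with the 2-OH free and the 4-OMe in place. No selective demethylation is needed, and on this point it is better than the chosen plan. No aryne and no excess alkyllithium are involved.
- Against: A3 and A4 are both moisture-sensitive and must be prepared, from an acetoacetate ester by two silylations and from a ketene acetal by acylation. The orientation of the two partners decides between the wanted arene and its isomer with the pentyl group para to the ester. A5 is a hindered, chelated methyl ester whose hydrolysis to 9 needs hot hydroxide.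
- Comparison: both plans form two C–C bonds of ring A in one flask and are equal on that count. The alternative closes a ring by a Mukaiyama-type conjugate addition and aldol sequence, while the chosen step adds to a preformed ring. After the key step each needs one further step to reach 9 (ester hydrolysis there, demethylation here), so they are equal there too. Counting the preparation of A3 and A4, the alternative needs about five steps to 9 against three for steps 1 to 3.

Alternative 3: Ring B is cut at C1–C2 and C5–C6 into 1,1-dimethoxy-3-(trimethylsilyloxy)buta-1,3-diene (A6) and benzyl oct-2-ynoate (A7). A (4+2) cycloaddition would join the CH2 terminus of A6 to the pentyl-bearing alkyne carbon; loss of one acetal methoxy group and of the silyl group would give benzyl 4-hydroxy-2-methoxy-6-pentylbenzoate (A8).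
- In favour: the regiochemistry follows from the matched polarisation of diene and ynoate. A8 has a single free hydroxyl, at C4, which is exactly the acylation site, so depside formation would be unambiguous; step 5 of the chosen plan relies instead on the lower reactivity of a chelated phenol, and on this point the alternative is better.
- Against: A7 carries an alkyl group on its β-carbon and is only a moderate dienophile, so heat would be needed with a hydrolytically labile diene. The extra methyl ether on C2 of ring B must later be removed, either after coupling with BCl3 in the presence of the depside ester, or before coupling, which returns to A2 and gives up the advantage.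
- Comparison: like alternative 1 it builds the ring that can be bought. Mechanistically it is a pericyclic benzannulation against a polar aryne addition. It would need roughly five steps for a fragment that the chosen plan obtains in one, plus a chelation-controlled demethylation of the same kind as step 3. The two plans are therefore equal in their reliance on chelation-controlled demethylation, and the alternative is behind in step count.

Key step: step 2

Remark on the chemistry: the acylating species of step 5 is taken to be the mixed carboxylic–trifluoroacetic anhydride 12 (or the aroylium ion it releases); compounds 3 and 10 are taken as purchasable.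

## Route

Step 1
Reactants: 1 1-chloropentane
Product: 2 pentyllithium (hexane solution, filtered and titrated)
Conditions: Li (1% Na, 2.2 equiv), hexane, 35–40 °C, Ar; filter, titrate
Reagents that add atoms: lithium metal, [Li]
Why: Reductive lithiation of a primary alkyl chloride by lithium metal is the standard preparation of primary alkyllithiums; the chloride and the hydrocarbon solvent keep Wurtz coupling low and LiCl precipitates.

Step 2
Reactants: 3 1-fluoro-3,5-dimethoxybenzene; 2 pentyllithium; 4 carbon dioxide
Product: 8 2,4-dimethoxy-6-pentylbenzoic acid, via 2-fluoro-4,6-dimethoxyphenyllithium 5 (not isolated), via 3,5-dimethoxybenzyne 6 (not isolated), via 2,4-dimethoxy-6-pentylphenyllithium 7 (not isolated)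
Conditions: 3 added to 2 (2.6 equiv), THF–hexane, −78 °C, 1 h; → −20 °C, 2 h; −78 °C, dry CO2 (g), → rt; aq. HCl
Reagents that add atoms: none
Why: The first equivalent of 2 removes the proton between fluorine and a methoxy group of 3, the most acidic site because fluorine is the strongest inductive acidifier on the ring, and gives 5, which persists at −78 °C. On warming, 5 expels LiF to form aryne 6; the two fluorine-flanked positions of 3 are equivalent by symmetry, so only one aryne can arise. A second equivalent of 2 adds to the aryne carbon meta to the neighbouring methoxy group (carbolithiation), since the carbanion then develops ortho to oxygen, where the electron-withdrawing C–O bond and O–Li coordination stabilise it, giving 7. Carboxylation of 7 by 4 forms the second C–C bond, so that the pentyl-bearing C6 and the carboxyl-bearing C1 of ring A are set in one flask with the C2 and C4 oxygens already present. The closest known reaction type is the generation of 3-alkoxyarynes from 3-fluoroanisoles with alkyllithiums, followed by regioselective nucleophile addition and electrophilic trapping of the ortho-alkoxyaryllithium. No ring is closed and no stereocenter is formed. The step needs lithiation beside fluorine and not between the two methoxy groups (secured by the low temperature and the higher kinetic acidity next to fluorine) and addition of 2 distal to the methoxy group (secured by the inductive polarisation of 6); adding 3 to an excess of 2 keeps 7 from adding to 6.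

Step 3
Reactants: 8 2,4-dimethoxy-6-pentylbenzoic acid
Product: 9 2-hydroxy-4-methoxy-6-pentylbenzoic acid
Conditions: BCl3 (1 M in CH2Cl2, 3 equiv), CH2Cl2, −78 → 0 °C; ice–water
Reagents that add atoms: none
Why: Chelation-directed ether cleavage: boron bound to the carboxyl oxygen also binds the ortho methoxy oxygen in a six-membered chelate, chloride removes the methyl group of that ether only, and the non-chelated 4-OMe is left untouched at this temperature; hydrolytic work-up releases the acid.

Step 4
Reactants: 10 olivetolic acid (2,4-dihydroxy-6-pentylbenzoic acid)
Product: 11 benzyl 2,4-dihydroxy-6-pentylbenzoate
Conditions: BnBr (1.05 equiv), KHCO3 (1.2 equiv), DMF, rt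
Reagents that add atoms: benzyl bromide, BrCc1ccccc1
Why: SN2 alkylation of the carboxylate; bicarbonate ionises the carboxylic acid but not the phenols, so the benzyl group goes to the carboxylate oxygen, and room temperature avoids decarboxylation.

Step 5
Reactants: 9 2-hydroxy-4-methoxy-6-pentylbenzoic acid; 11 benzyl 2,4-dihydroxy-6-pentylbenzoate
Product: 13 benzyl 2-hydroxy-4-[(2-hydroxy-4-methoxy-6-pentylbenzoyl)oxy]-6-pentylbenzoate, via mixed trifluoroacetic anhydride 12 (not isolated)
Conditions: (CF3CO)2O (4 equiv), toluene, 0 °C → rt; evaporate; aq. NaHCO3 wash
Reagents that add atoms: none
Why: Dehydrative esterification through a mixed anhydride: trifluoroacetic anhydride converts 9 into 12, which transfers its electron-rich aroyl group to the 4-OH of 11, the only phenol of either partner that is not hydrogen-bonded to and flanked by a carbonyl group; any aryl trifluoroacetate formed in passing is cleaved on aqueous work-up.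

Step 6
Reactants: 13 benzyl 2-hydroxy-4-[(2-hydroxy-4-methoxy-6-pentylbenzoyl)oxy]-6-pentylbenzoate
Product: 14 perlatolic acid (2-hydroxy-4-[(2-hydroxy-4-methoxy-6-pentylbenzoyl)oxy]-6-pentylbenzoic acid)
Conditions: H2 (1 atm), 10% Pd/C, EtOAc, rt
Reagents that add atoms: none
Why: Catalytic hydrogenolysis of the benzyl ester O–CH2 bond under neutral conditions; the depside ester, the aryl methyl ether and the phenols are inert, and room temperature avoids decarboxylation of the liberated acid.

## Compound list

1 | 1-chloropentane | CCCCCCl | starting material
2 | pentyllithium | [Li]CCCCC | intermediate
3 | 1-fluoro-3,5-dimethoxybenzene | COc1cc(F)cc(OC)c1 | starting material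
4 | carbon dioxide | O=C=O | starting material
5 | 2-fluoro-4,6-dimethoxyphenyllithium (not isolated) | [Li]c1c(F)cc(OC)cc1OC | intermediate
6 | 3,5-dimethoxybenzyne (not isolated) | COC1=CC(OC)=CC#C1 | intermediate
7 | 2,4-dimethoxy-6-pentylphenyllithium (not isolated) | [Li]c1c(CCCCC)cc(OC)cc1OC | intermediate
8 | 2,4-dimethoxy-6-pentylbenzoic acid | CCCCCc1cc(OC)cc(OC)c1C(=O)O | intermediate
9 | 2-hydroxy-4-methoxy-6-pentylbenzoic acid | CCCCCc1cc(OC)cc(O)c1C(=O)O | intermediate
10 | olivetolic acid (2,4-dihydroxy-6-pentylbenzoic acid) | CCCCCc1cc(O)cc(O)c1C(=O)O | starting material
11 | benzyl 2,4-dihydroxy-6-pentylbenzoate | CCCCCc1cc(O)cc(O)c1C(=O)OCc1ccccc1 | intermediate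
12 | 2-hydroxy-4-methoxy-6-pentylbenzoic trifluoroacetic anhydride (not isolated) | CCCCCc1cc(OC)cc(O)c1C(=O)OC(=O)C(F)(F)F | intermediate
13 | benzyl 2-hydroxy-4-[(2-hydroxy-4-methoxy-6-pentylbenzoyl)oxy]-6-pentylbenzoate | CCCCCc1cc(OC(=O)c2c(O)cc(OC)cc2CCCCC)cc(O)c1C(=O)OCc1ccccc1 | intermediate
14 | perlatolic acid | CCCCCc1cc(OC(=O)c2c(O)cc(OC)cc2CCCCC)cc(O)c1C(=O)O | target

## Step count and least certain steps

Total step count: 6. Longest linear sequence: 5 steps (steps 1, 2, 3, 5 and 6); step 4 is a one-step convergent branch.

Step 2 (key step). The most likely failures are:
- partial deprotonation of 3 between the two methoxy groups, which gives an aryllithium that cannot eliminate LiF and is simply carboxylated;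
- addition of 7 to 6 when the local excess of 2 is lost, leading to biaryl oligomers;
- attack of surplus 2 on the lithium carboxylate, giving a ketone after work-up.

Hexanoic acid from the excess of 2 and CO2 will also accompany the product and has to be removed under vacuum or by crystallisation. The fallback gives up the aryne and takes the ring A skeleton from the ring B series. It sets out from 11: exhaustive O-methylation (MeI in excess, K2CO3, DMF, 50 °C) should give benzyl 2,4-dimethoxy-6-pentylbenzoate F1, and hydrogenolysis (H2, Pd/C, EtOAc) should then release the acid. The fallback comes back to the route at 8.

Step 3. Protodecarboxylation of the electron-rich acid under the Lewis and Brønsted acidic conditions is the main risk. Incomplete cleavage is also possible, because a boron carboxylate chelates the neighbouring ether less firmly than an ester or ketone does, and warming to force it could cleave the second ether as well. The fallback moves the demethylation to an ester, where the chelate is the classical case. It sets out from 8: esterification (MeI, K2CO3, DMF, rt) should give methyl 2,4-dimethoxy-6-pentylbenzoate F2, and BCl3 in CH2Cl2 at −78 to 0 °C should give methyl 2-hydroxy-4-methoxy-6-pentylbenzoate F3. Hydrolysis of this hindered ester with KOH in aqueous DMSO at about 80 °C, followed by cold acidification, returns to the route at 9.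

Step 5. Activation of an acid that carries its own free ortho hydroxyl may lead to self-acylation and oligomeric depsides. Acylation of 11 at the wrong oxygen, or at the activated ring carbon between its two hydroxyls, is also possible under the acidic conditions. The fallback protects the hydroxyl and changes the acylation to an acid chloride under basic conditions. It sets out from 9:
- double benzylation (BnBr, K2CO3, DMF, 60 °C) should give benzyl 2-(benzyloxy)-4-methoxy-6-pentylbenzoate F4;
- hydrolysis (KOH, aqueous DMSO, 80 °C) should give 2-(benzyloxy)-4-methoxy-6-pentylbenzoic acid F5;
- oxalyl chloride with catalytic DMF in CH2Cl2 should give 2-(benzyloxy)-4-methoxy-6-pentylbenzoyl chloride F6;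
- acylation of 11 at its more acidic, non-chelated 4-OH (K2CO3, acetone, rt) should give benzyl 4-{[2-(benzyloxy)-4-methoxy-6-pentylbenzoyl]oxy}-2-hydroxy-6-pentylbenzoate F7.

Hydrogenolysis of F7 under the conditions of step 6 removes both benzyl groups, so the fallback comes back to the route at 14.

Step 4. Competing benzylation of the non-chelated 4-OH, or loss of CO2 from 10 if the mixture is warmed, would lower the supply of 11. The fallback avoids any alkylating agent. It sets out from 10: condensation with acetone in trifluoroacetic acid and trifluoroacetic anhydride should tie the carboxyl and the 2-OH together as 7-hydroxy-2,2-dimethyl-5-pentyl-4H-1,3-benzodioxin-4-one F8. Opening of this acylal with benzyl alcohol and K2CO3 in DMF at 60 °C releases acetone and returns to the route at 11.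

## Further compounds

F1 | step 2 | benzyl 2,4-dimethoxy-6-pentylbenzoate | CCCCCc1cc(OC)cc(OC)c1C(=O)OCc1ccccc1
F2 | step 3 | methyl 2,4-dimethoxy-6-pentylbenzoate | CCCCCc1cc(OC)cc(OC)c1C(=O)OC
F3 | step 3 | methyl 2-hydroxy-4-methoxy-6-pentylbenzoate | CCCCCc1cc(OC)cc(O)c1C(=O)OC
F4 | step 5 | benzyl 2-(benzyloxy)-4-methoxy-6-pentylbenzoate | CCCCCc1cc(OC)cc(OCc2ccccc2)c1C(=O)OCc1ccccc1
F5 | step 5 | 2-(benzyloxy)-4-methoxy-6-pentylbenzoic acid | CCCCCc1cc(OC)cc(OCc2ccccc2)c1C(=O)O
F6 | step 5 | 2-(benzyloxy)-4-methoxy-6-pentylbenzoyl chloride | CCCCCc1cc(OC)cc(OCc2ccccc2)c1C(Cl)=O
F7 | step 5 | benzyl 4-{[2-(benzyloxy)-4-methoxy-6-pentylbenzoyl]oxy}-2-hydroxy-6-pentylbenzoate | CCCCCc1cc(OC(=O)c2c(OCc3ccccc3)cc(OC)cc2CCCCC)cc(O)c1C(=O)OCc1ccccc1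
F8 | step 4 | 7-hydroxy-2,2-dimethyl-5-pentyl-4H-1,3-benzodioxin-4-one | CCCCCc1cc(O)cc2OC(C)(C)OC(=O)c12
A1 | alternative 1 | benzyl 3,5,7-trioxododecanoate | CCCCCC(=O)CC(=O)CC(=O)CC(=O)OCc1ccccc1
A2 | alternative 1 | benzyl 2,4-dihydroxy-6-pentylbenzoate | CCCCCc1cc(O)cc(O)c1C(=O)OCc1ccccc1
A3 | alternative 2 | 1-methoxy-1,3-bis(trimethylsilyloxy)buta-1,3-diene (double-bond geometry not specified) | COC(O[Si](C)(C)C)=CC(=C)O[Si](C)(C)C
A4 | alternative 2 | 1,1-dimethoxyoct-1-en-3-one | CCCCCC(=O)C=C(OC)OC
A5 | alternative 2 | methyl 2-hydroxy-4-methoxy-6-pentylbenzoate | CCCCCc1cc(OC)cc(O)c1C(=O)OC
A6 | alternative 3 | 1,1-dimethoxy-3-(trimethylsilyloxy)buta-1,3-diene | COC(OC)=CC(=C)O[Si](C)(C)C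
A7 | alternative 3 | benzyl oct-2-ynoate | CCCCCC#CC(=O)OCc1ccccc1
A8 | alternative 3 | benzyl 4-hydroxy-2-methoxy-6-pentylbenzoate | CCCCCc1cc(O)cc(OC)c1C(=O)OCc1ccccc1
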